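**Retrosynthetic overview**

1. Digriseophene A (14) comes from its A-ring tetra-MOM ether 13 by acetal cleavage.
2. 13 is disconnected at the two B-ring C4–O bonds to the 4-deoxy dimer 11 (iridium C–H borylation, then B→O exchange). This rests on B-ring C4 (ring numbered from the carbonyl-bearing carbon) being the only aromatic carbon of the skeleton whose two ring neighbours both carry hydrogen: B-ring C3–H adjoins the C2 methyl, B-ring C5–H adjoins the C6 methoxy, and the single A-ring C–H (C5) lies between the C4 methoxy and the C6 oxygen.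
3. 11 comes from tetraphenol 10 (MOM protection), and 10 from two molecules of benzophenone 7 plus formaldehyde, which forms both ArCH2–Ar bonds at A-ring C3.
4. 7 comes from 5-methoxyresorcinol bis-MOM ether 2 and aldehyde 3: ortho-lithiation between the two OMOM groups, addition, oxidation and MOM removal form the aryl–carbonyl bond.
5. No ring is formed; both benzene rings of each half are bought intact. Bond order: A–C(O)–B, then the CH2 bridge, then B-ring C4–O.

Key step: step 7

Remark 1: the target SMILES carries no stereodescriptor and the molecule has no stereogenic element. The only stereocentre on the route, the carbinol carbon of 5, is racemic and is erased in step 3.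
Remark 2: the aryl–carbonyl bond is made on the monomer, before the methylene bridge exists, because the doubly benzylic CH2 of a bis(alkoxyaryl)methane would compete with the ring C–H for butyllithium.

**Route**

Step 1
Reactants: 1 5-methoxyresorcinol
Product: 2 1-methoxy-3,5-bis(methoxymethoxy)benzene
Conditions: MOMCl (2.5 equiv), i-Pr2NEt (3 equiv), CH2Cl2, 0 °C to rt
Reagents that add atoms: chloromethyl methyl ether (MOMCl), COCCl
Why: O-alkylation of both phenols by the hard, oxocarbenium-like electrophile (Williamson-type acetal formation) should give the bis-MOM ether that serves as the directing group in step 2.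

Step 2
Reactants: 2 1-methoxy-3,5-bis(methoxymethoxy)benzene; 3 2-methoxy-6-methylbenzaldehyde
Product: 5 rac-[4-methoxy-2,6-bis(methoxymethoxy)phenyl](2-methoxy-6-methylphenyl)methanol, via aryllithium 4 (not isolated)
Conditions: n-BuLi (1.1 equiv), THF, 0 °C, 1 h; then 3, −78 °C to rt; H2O
Reagents that add atoms: n-butyllithium, [Li]CCCC (supplies the lithium of 4; no atom of it remains in 5)
Why: Directed ortho-metalation should remove the C–H flanked by two chelating OMOM groups in preference to the two C–H bonds next to the weaker methoxy director, and the aryllithium then adds 1,2 to the aldehyde; the carbinol centre forms as the racemate and is removed in step 3.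

Step 3
Reactants: 5 rac-[4-methoxy-2,6-bis(methoxymethoxy)phenyl](2-methoxy-6-methylphenyl)methanol
Product: 6 [4-methoxy-2,6-bis(methoxymethoxy)phenyl](2-methoxy-6-methylphenyl)methanone
Conditions: Dess–Martin periodinane (1.5 equiv), pyridine, CH2Cl2, rt
Reagents that add atoms: none
Why: Dess–Martin oxidation of a secondary diaryl carbinol tolerates the four ortho substituents and the near-neutral medium leaves the MOM acetals intact.

Step 4
Reactants: 6 [4-methoxy-2,6-bis(methoxymethoxy)phenyl](2-methoxy-6-methylphenyl)methanone
Product: 7 (2,6-dihydroxy-4-methoxyphenyl)(2-methoxy-6-methylphenyl)methanone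
Conditions: conc. HCl (cat.), MeOH, 50 °C
Reagents that add atoms: none
Why: Acid-catalysed transacetalisation of the aryl MOM ethers to methanol (acetal cleavage) should free both phenols while the methyl ethers and the hindered ketone are inert.

Step 5
Reactants: 7 (2,6-dihydroxy-4-methoxyphenyl)(2-methoxy-6-methylphenyl)methanone (two molecules); 8 formaldehyde (as 37% aqueous solution)
Product: 10 bis[2,4-dihydroxy-6-methoxy-3-(2-methoxy-6-methylbenzoyl)phenyl]methane, via hydroxymethyl adduct 9 (not isolated)
Conditions: 37% aq. CH2O (0.4 equiv relative to 7), 1% aq. NaOH, 0 °C to rt; then dil. HCl; excess 7 recovered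
Reagents that add atoms: none
Why: Phenol–formaldehyde condensation (Lederer–Manasse hydroxymethylation of the phenolate at A-ring C3, which is equivalent to C5 and the only free nucleophilic site, then an o-quinone methide and Michael addition of a second phenolate) should give the methylene-bridged dimer, the deficit of formaldehyde holding back chain growth.

Step 6
Reactants: 10 bis[2,4-dihydroxy-6-methoxy-3-(2-methoxy-6-methylbenzoyl)phenyl]methane
Product: 11 bis[6-methoxy-3-(2-methoxy-6-methylbenzoyl)-2,4-bis(methoxymethoxy)phenyl]methane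
Conditions: NaH (6 equiv), MOMCl (6 equiv), DMF, 0 °C to rt
Reagents that add atoms: chloromethyl methyl ether (MOMCl), COCCl
Why: Irreversible deprotonation with NaH in DMF breaks the OH···O=C hydrogen bonds, so that O-alkylation (Williamson-type acetal formation) should cap all four hindered phenols and leave no O–H for the iridium step.

Step 7
Reactants: 11 bis[6-methoxy-3-(2-methoxy-6-methylbenzoyl)-2,4-bis(methoxymethoxy)phenyl]methane
Product: 13 bis[3-(4-hydroxy-2-methoxy-6-methylbenzoyl)-6-methoxy-2,4-bis(methoxymethoxy)phenyl]methane, via bis(pinacolboronate) 12 (not isolated)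
Conditions: [Ir(OMe)(cod)]2 (5 mol%), dtbpy (10 mol%), B2pin2 (2.5 equiv), THF, 80 °C; then NaBO3·4H2O (6 equiv), THF–H2O, rt
Reagents that add atoms: bis(pinacolato)diboron, CC1(C)OB(OC1(C)C)B1OC(C)(C)C(C)(C)O1 (boryl groups of 12); sodium perborate tetrahydrate, O.O.O.O.[Na+].[O-]OB=O (phenol oxygens of 13)
Why: An Ir(III) tris(boryl) bipyridine complex formed from the precatalyst, dtbpy and B2pin2 should cleave an aromatic C–H bond by oxidative addition, release the aryl boronate by reductive elimination and be regenerated by B2pin2, after which perborate adds to boron and a 1,2-aryl shift from boron to oxygen with hydrolysis gives the phenol. The closest known reaction type is the sterically governed iridium-catalysed C–H borylation of 1,2,3-trisubstituted arenes at the remote 5-position with one-pot oxidation to 3,4,5-trisubstituted phenols. No ring is closed and no stereocentre is created; two C–O bonds are formed by way of two C–B bonds. The step needs site selectivity among four kinds of aromatic C–H per half, and the substrate secures it sterically: B-ring C4–H alone has hydrogen on both neighbouring carbons, whereas B-ring C3–H is ortho to the methyl, B-ring C5–H is ortho to the methoxy and the lone A-ring C–H is wedged between OMe and OMOM. The MOM ethers offer no competing aryl C–H, and the carbonyl, shielded by four ortho substituents, should resist reduction by HBpin. Perborate at room temperature is chosen over hot alkaline peroxide so that the new para-hydroxyaryl ketone is not exposed to Dakin-type cleavage.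

Step 8
Reactants: 13 bis[3-(4-hydroxy-2-methoxy-6-methylbenzoyl)-6-methoxy-2,4-bis(methoxymethoxy)phenyl]methane
Product: 14 digriseophene A
Conditions: conc. HCl (cat.), MeOH, 40 °C
Reagents that add atoms: none
Why: Acid-catalysed acetal cleavage of the four aryl MOM ethers, as in step 4, should give the hexaphenol under conditions mild enough to leave the diarylmethane bridge and the methyl ethers intact.

**Compound list**

1 | 5-methoxyresorcinol (5-methoxybenzene-1,3-diol) | COc1cc(O)cc(O)c1 | starting material
2 | 1-methoxy-3,5-bis(methoxymethoxy)benzene | COCOc1cc(OC)cc(OCOC)c1 | intermediate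
3 | 2-methoxy-6-methylbenzaldehyde | COc1cccc(C)c1C=O | starting material
4 | [4-methoxy-2,6-bis(methoxymethoxy)phenyl]lithium | [Li]c1c(OCOC)cc(OC)cc1OCOC | intermediate (not isolated)
5 | rac-[4-methoxy-2,6-bis(methoxymethoxy)phenyl](2-methoxy-6-methylphenyl)methanol (racemate) | COCOc1cc(OC)cc(OCOC)c1C(O)c1c(C)cccc1OC | intermediate
6 | [4-methoxy-2,6-bis(methoxymethoxy)phenyl](2-methoxy-6-methylphenyl)methanone | COCOc1cc(OC)cc(OCOC)c1C(=O)c1c(C)cccc1OC | intermediate
7 | (2,6-dihydroxy-4-methoxyphenyl)(2-methoxy-6-methylphenyl)methanone | COc1cc(O)c(C(=O)c2c(C)cccc2OC)c(O)c1 | intermediate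
8 | formaldehyde | C=O | starting material
9 | [2,6-dihydroxy-3-(hydroxymethyl)-4-methoxyphenyl](2-methoxy-6-methylphenyl)methanone | COc1cc(O)c(C(=O)c2c(C)cccc2OC)c(O)c1CO | intermediate (not isolated)
10 | bis[2,4-dihydroxy-6-methoxy-3-(2-methoxy-6-methylbenzoyl)phenyl]methane | COc1cc(O)c(C(=O)c2c(C)cccc2OC)c(O)c1Cc1c(OC)cc(O)c(C(=O)c2c(C)cccc2OC)c1O | intermediate
11 | bis[6-methoxy-3-(2-methoxy-6-methylbenzoyl)-2,4-bis(methoxymethoxy)phenyl]methane (key-step precursor) | COc1cc(OCOC)c(C(=O)c2c(C)cccc2OC)c(OCOC)c1Cc1c(OC)cc(OCOC)c(C(=O)c2c(C)cccc2OC)c1OCOC | intermediate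
12 | bis{6-methoxy-3-[2-methoxy-6-methyl-4-(4,4,5,5-tetramethyl-1,3,2-dioxaborolan-2-yl)benzoyl]-2,4-bis(methoxymethoxy)phenyl}methane | COc1cc(OCOC)c(C(=O)c2c(C)cc(B3OC(C)(C)C(C)(C)O3)cc2OC)c(OCOC)c1Cc1c(OC)cc(OCOC)c(C(=O)c2c(C)cc(B3OC(C)(C)C(C)(C)O3)cc2OC)c1OCOC | intermediate (not isolated)
13 | bis[3-(4-hydroxy-2-methoxy-6-methylbenzoyl)-6-methoxy-2,4-bis(methoxymethoxy)phenyl]methane (key-step product) | COc1cc(OCOC)c(C(=O)c2c(C)cc(O)cc2OC)c(OCOC)c1Cc1c(OC)cc(OCOC)c(C(=O)c2c(C)cc(O)cc2OC)c1OCOC | intermediate
14 | digriseophene A, bis[2,4-dihydroxy-3-(4-hydroxy-2-methoxy-6-methylbenzoyl)-6-methoxyphenyl]methane | COc1cc(O)c(C(=O)c2c(C)cc(O)cc2OC)c(O)c1Cc1c(OC)cc(O)c(C(=O)c2c(C)cc(O)cc2OC)c1O | target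

**Step count**

Total steps: 8. Longest linear sequence: 8 (1 to 14); 3 and 8 are bought.

**Steps most likely to fail**

Step 7. The second C–H borylation may stall after the first, borylation may leak to the C–H ortho to the B-ring methoxy, the catalyst may be tied up by the many ether oxygens, or the para-hydroxyaryl ketone may be over-oxidised during the boron-to-oxygen exchange. The fallback brings the B-ring oxygen in with the aldehyde. It sets out from 2 and comes back at 14. Purchased 4-hydroxy-2-methoxy-6-methylbenzaldehyde F1 is protected (MOMCl, i-Pr2NEt, CH2Cl2) as 2-methoxy-4-(methoxymethoxy)-6-methylbenzaldehyde F2. Compound 2 is lithiated to 4 as in step 2 and added to F2 to give rac-[4-methoxy-2,6-bis(methoxymethoxy)phenyl][2-methoxy-4-(methoxymethoxy)-6-methylphenyl]methanol F3. Dess–Martin oxidation should give [4-methoxy-2,6-bis(methoxymethoxy)phenyl][2-methoxy-4-(methoxymethoxy)-6-methylphenyl]methanone F4. HCl in methanol removes all three MOM groups to give (2,6-dihydroxy-4-methoxyphenyl)(4-hydroxy-2-methoxy-6-methylphenyl)methanone F5. Bridging of F5 with 0.4 equiv of formaldehyde 8 in dilute NaOH, through [2,6-dihydroxy-3-(hydroxymethyl)-4-methoxyphenyl](4-hydroxy-2-methoxy-6-methylphenyl)methanone F6 (not isolated), should give 14 directly, because the B-ring phenol para to the carbonyl is a far weaker carbon nucleophile than the phloroglucinol-type A ring.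

Step 5. Each half of dimer 10 keeps one nucleophilic A-ring C–H, so chain growth to trimers and higher oligomers, or base-mediated exchange of the methylene bridge, may erode the yield of the dimer. The fallback separates the two C–C bond formations. It sets out from 7 and comes back at 10. Compound 7 is aminomethylated once with N,N-dimethylmethyleneiminium iodide (1 equiv, CH2Cl2, 0 °C) to give the Mannich base {3-[(dimethylamino)methyl]-2,6-dihydroxy-4-methoxyphenyl}(2-methoxy-6-methylphenyl)methanone F7, which is isolated. F7 is then heated with a twofold excess of 7 in dioxane at 100 °C; slow thermal loss of dimethylamine gives an o-quinone methide that is trapped by 7 to give 10.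

Step 2. Metalation may compete at the C–H between the methoxy and one OMOM group, giving a regioisomeric carbinol that is hard to separate. The fallback uses a threefold-symmetric nucleophile in which all ring C–H bonds are equivalent, and sets the methyl ether afterwards. It sets out from 3 and comes back at 7, at the cost of one extra step. Purchased phloroglucinol F8 is converted (MOMCl, i-Pr2NEt, CH2Cl2) into 1,3,5-tris(methoxymethoxy)benzene F9. Lithiation with n-BuLi in THF gives [2,4,6-tris(methoxymethoxy)phenyl]lithium F10 (not isolated), which is added to 3 to give rac-(2-methoxy-6-methylphenyl)[2,4,6-tris(methoxymethoxy)phenyl]methanol F11. Dess–Martin oxidation gives (2-methoxy-6-methylphenyl)[2,4,6-tris(methoxymethoxy)phenyl]methanone F12, and HCl in methanol gives (2-methoxy-6-methylphenyl)(2,4,6-trihydroxyphenyl)methanone F13. Mono-O-methylation of F13 (Me2SO4, 1.0 equiv, K2CO3, acetone, rt) should take place at the para hydroxyl, which alone is not hydrogen-bonded to the carbonyl and is the most acidic, to give 7.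

**Further compounds**

F1 | step 7 | 4-hydroxy-2-methoxy-6-methylbenzaldehyde (bought) | COc1cc(O)cc(C)c1C=O
F2 | step 7 | 2-methoxy-4-(methoxymethoxy)-6-methylbenzaldehyde | COCOc1cc(C)c(C=O)c(OC)c1
F3 | step 7 | rac-[4-methoxy-2,6-bis(methoxymethoxy)phenyl][2-methoxy-4-(methoxymethoxy)-6-methylphenyl]methanol | COCOc1cc(OC)cc(OCOC)c1C(O)c1c(C)cc(OCOC)cc1OC
F4 | step 7 | [4-methoxy-2,6-bis(methoxymethoxy)phenyl][2-methoxy-4-(methoxymethoxy)-6-methylphenyl]methanone | COCOc1cc(OC)cc(OCOC)c1C(=O)c1c(C)cc(OCOC)cc1OC
F5 | step 7 | (2,6-dihydroxy-4-methoxyphenyl)(4-hydroxy-2-methoxy-6-methylphenyl)methanone | COc1cc(O)c(C(=O)c2c(C)cc(O)cc2OC)c(O)c1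
F6 | step 7 | [2,6-dihydroxy-3-(hydroxymethyl)-4-methoxyphenyl](4-hydroxy-2-methoxy-6-methylphenyl)methanone (not isolated) | COc1cc(O)c(C(=O)c2c(C)cc(O)cc2OC)c(O)c1CO
F7 | step 5 | {3-[(dimethylamino)methyl]-2,6-dihydroxy-4-methoxyphenyl}(2-methoxy-6-methylphenyl)methanone | COc1cc(O)c(C(=O)c2c(C)cccc2OC)c(O)c1CN(C)C
F8 | step 2 | phloroglucinol (bought) | Oc1cc(O)cc(O)c1
F9 | step 2 | 1,3,5-tris(methoxymethoxy)benzene | COCOc1cc(OCOC)cc(OCOC)c1
F10 | step 2 | [2,4,6-tris(methoxymethoxy)phenyl]lithium (not isolated) | [Li]c1c(OCOC)cc(OCOC)cc1OCOC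
F11 | step 2 | rac-(2-methoxy-6-methylphenyl)[2,4,6-tris(methoxymethoxy)phenyl]methanol | COCOc1cc(OCOC)cc(OCOC)c1C(O)c1c(C)cccc1OC
F12 | step 2 | (2-methoxy-6-methylphenyl)[2,4,6-tris(methoxymethoxy)phenyl]methanone | COCOc1cc(OCOC)cc(OCOC)c1C(=O)c1c(C)cccc1OC
F13 | step 2 | (2-methoxy-6-methylphenyl)(2,4,6-trihydroxyphenyl)methanone | COc1cccc(C)c1C(=O)c1c(O)cc(O)cc1O
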